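The runs were computed with constants of no real substance; the scatter is artificial.

| flask | solid substrate | remark | time |
|---|---|---|---|
| Wednesday's | 6 mM | run made earlier |  |
| Monday's | 9 mM | run made earlier |  |
| flask | 12 mM |  | 8.0 h |

| run | time / h | solid substrate / % | target / % |
|---|---|---|---|
| Wednesday's | 0.500 | 61.2 | 0.7 |
| Wednesday's | 1.33 | 0.3 | 5.9 |
| Wednesday's | 2.50 | 0.1 | 6.7 |
| Wednesday's | 4.00 | 0 | 4.9 |
| Wednesday's | 6.00 | 0.9 | 4.1 |
| Wednesday's | 8.00 | 0.4 | 5.5 |
| Wednesday's | 10.0 | 0.8 | 4.8 |
| Monday's | 0.500 | 73.9 | 0.1 |
| Monday's | 1.33 | 32.8 | 3.8 |
| Monday's | 2.50 | 0 | 4.0 |
| Monday's | 4.00 | 0 | 4.9 |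
| Monday's | 6.00 | 0.7 | 4.6 |
| Monday's | 8.00 | 0 | 4.2 |
| Monday's | 10.0 | 0 | 4.5 |

(scatter of a reading: 1 percentage point)

- amounts and yields of target count crystals too
- given per volume of solution although it is solid: solid substrate, crystals
- what was read earlier has a scatter of 1 percentage point, one standard deviation
- steps under discussion: starting material <-> target; target <-> isomer of the product A; isomer of the product A <-> isomer of the product B; isomer of the product B <-> starting material; solid substrate <-> starting material; starting material <-> dormant form; crystals <-> target
- at the start none of the solid substrate is in solution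
- what has only dissolved of solid substrate counts as not reacted
- what has gone from starting material into another species counts as reacted, even if it can come back
- starting material means what is dissolved; the solid is not counted in it

- part of the solid substrate that has turned into other species by 8.0 h (what has only dissolved does not count)
- how much target there is at 8.0 h, in percent of the solid substrate charged
- how much starting material there is at 8.0 h, in percent of the solid substrate charged

Amounts, not percentages, show how this solid behaves. In the first 0.500 h, Wednesday's run loses solid substrate at 4.66 mM h⁻¹ and Monday's at 4.70 mM h⁻¹, so these two readings of the rate agree although Monday's charge is larger. My bench rule follows from this: r, the dissolving rate, is the mean of these two losses in mM per hour, 4.68 mM h⁻¹, and for as long as the rate holds at r, the solid lasts for its charge divided by r. This reads as zero order in the solid, a plateau like Vmax, so I take the concentration that sets the rate to be that of dissolved starting material, which was not read. Monday's solid still gives 4.46 mM h⁻¹ in its second stretch, 0.953 of r, so I conclude that dissolved starting material has not piled up.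

In this flask I place the rule's border at the end of the solid. For this flask, charge over r gives 2.57 h, a ratio of 0.321 to the asked time. I therefore expect conv and starting material to add up to 100 %, with starting material small, and target near the last readings, 4.8 % and 4.5 %.

The forecast gives 60 %, 4.7 % and 40 %, saying “Starting material was never measured, so y_A is only a guess”, and I differ from it in expecting a low starting material. The flask gives 93.2 %, 4.64 % and 6.81 %.

    starting material ⇌ target (K = 0.680, k = 0.0120 min⁻¹)
    target ⇌ isomer of the product A (K = 0.780, k = 0.310 min⁻¹)
    isomer of the product A ⇌ isomer of the product B (K = 0.910, k = 0.0310 min⁻¹)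
    isomer of the product B ⇌ starting material (k = 0.0120 min⁻¹)
    solid substrate ⇌ starting material, rate k5*(cs5 - [starting material]) while solid is left; crystals form when [starting material] > cs5 (solubility = 8.40 mM, k = 0.00970 min⁻¹)
    starting material ⇌ dormant form (K = 12.0, k = 0.110 min⁻¹)
    crystals ⇌ target, rate k7*(cs7 - [target]) while solid is left; crystals form when [target] > cs7 (solubility = 4.30 mM, k = 5.70 min⁻¹)

In this flask, r leaves 68.8 % of the solid at 0.800 h, and the flask holds 69.6 %. The neighbour charged with 48 mM takes the same reckoning: charge over r is 10.3 h, longer than 8.0 h, so r leaves 22.0 % of its solid at that time. That neighbour holds 33.8 % of its charge as solid substrate, so on average 3.97 mM h⁻¹ left its solid, less than r. With its 2.55 mM of starting material at 8.00 h, that neighbour's dissolving rate, 0.0097 min⁻¹ times the gap to the solubility 8.4 mM, is 3.40 mM h⁻¹.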